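Ring A (C4a, C5, C6, C7, C8, C8a of the target) is a cyclohexenone whose enone C4a=C5–C6=O hides a 1,5-diketone between C6 and the ring B carbon C4a, with quaternary C8a as its α-carbon. Ring A is therefore formed by a Robinson annulation: the dienolate of a monocyclic ring B enone ketal, made by catalytic asymmetric conjugate methylation of a quinone monoketal, adds to an α-silyl vinyl ketone anti to the secondary methyl, and aldol condensation forms the dienone in the same operation. A silyl enol ether then masks ring A while the C2 ketone is reduced and acylated, and finally delivers the C7 hydroxyl.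

Key step: step 5

Remark: (S)-2-methylglycidol, 4,4-dimethoxycyclohexa-2,5-dien-1-one, triethyl 4-phosphonocrotonate and 3-(trimethylsilyl)but-3-en-2-one are taken as purchasable; each compound is numbered by its own systematic name, and the bicyclic compounds from 16 on share the numbering of the target.

Step 1
Reactants: 1 (S)-2-methylglycidol
Product: 2 (R)-2-methylbutane-1,2-diol
Conditions: MeMgBr (2.5 equiv), CuI (10 mol %), THF, −30 → 0 °C; aq. NH4Cl
Reagents that add atoms: methylmagnesium bromide, C[Mg]Br
Why: Copper-catalysed Grignard opening of the 2,2-disubstituted epoxide (SN2 at the CH2 terminus) leaves the bonds of the quaternary carbinol untouched, so its configuration is carried over from 1 (the descriptor changes from S to R only through the change in priorities).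

Step 2
Reactants: 2 (R)-2-methylbutane-1,2-diol; 3 triethyl 4-phosphonocrotonate
Product: 5 ethyl (2E,4E,6R)-6-hydroxy-6-methylocta-2,4-dienoate, via (R)-2-hydroxy-2-methylbutanal 4 (not isolated)
Conditions: 2-iodoxybenzoic acid, MeCN, 80 °C; filter; then 3, LiCl, DBU, MeCN, 0 °C → rt
Reagents that add atoms: none
Why: 2-Iodoxybenzoic acid should oxidise the primary hydroxyl of the 1,2-diol without glycol cleavage, and the vinylogous Horner–Wadsworth–Emmons olefination of the aldehyde under LiCl/amine conditions tolerates the free tertiary hydroxyl and should give the (2E,4E)-dienoate without touching the stereocentre.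

Step 3
Reactants: 5 ethyl (2E,4E,6R)-6-hydroxy-6-methylocta-2,4-dienoate
Product: 6 (2E,4E,6R)-6-hydroxy-6-methylocta-2,4-dienoic acid
Conditions: LiOH, THF/MeOH/H2O, rt; then 1 M HCl to pH 4, 0 °C
Reagents that add atoms: lithium hydroxide, [Li+].[OH-]
Why: Saponification of an ethyl ester that has no enolisable position, followed by mild acidification, should give the acid without affecting the tertiary carbinol or the diene geometry.

Step 4
Reactants: 7 4,4-dimethoxycyclohexa-2,5-dien-1-one
Product: 9 (5R,6R)-4,4-dimethoxy-5,6-dimethylcyclohex-2-en-1-one, via zinc enolate 8 (not isolated)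
Conditions: Me2Zn, Cu(OTf)2 (2 mol %), binaphthol-derived N,N-bis(1-phenylethyl)phosphoramidite (4 mol %, enantiomer giving 5R), toluene, −25 °C; then MeI, HMPA, 0 °C → rt
Reagents that add atoms: dimethylzinc, C[Zn]C; iodomethane, CI
Why: Copper-catalysed enantioselective conjugate addition with a phosphoramidite ligand desymmetrises the prochiral dienone and sets C5 under catalyst control, and the zinc enolate is C-methylated anti to that methyl (tandem conjugate addition–enolate alkylation); the C6 centre is erased again in step 5, so only C5 has to be controlled.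

Step 5
Reactants: 9 (5R,6R)-4,4-dimethoxy-5,6-dimethylcyclohex-2-en-1-one; 10 3-(trimethylsilyl)but-3-en-2-one
Product: 14 (4aR,5R)-4a,5-dimethyl-4,4a-dihydronaphthalene-2,6(3H,5H)-dione, via lithium dienolate 11 (not isolated), via silyl diketone 12 (not isolated), via dienone ketal 13 (not isolated)
Conditions: LiN(iPr)2, THF, −78 °C; 10, −78 → −30 °C; then KOH, MeOH, 0 °C → rt; then 1 M HCl, THF, rt
Reagents that add atoms: water, O
Why: LiN(iPr)2 removes the only enolisable hydrogen of 9 (C6–H; C4 is quaternary) to give the cross-conjugated dienolate 11, which adds to the α-silyl enone 10 (Michael addition) to give 12; methanolic KOH then cleaves the C–Si bond, the methyl ketone enolate attacks the ring B carbonyl (intramolecular aldol addition), E1cB dehydration gives the linear dienone 13, and the acid work-up hydrolyses the dimethyl ketal to the second ketone. The closest known reaction type is the Robinson annulation of 2,3-dimethylcyclohexanones with vinyl ketones or their α-silyl variants that is used for eremophilane skeletons. Ring A is closed by a 6-(enolexo)-exo-trig aldol addition. The new quaternary centre (C4a of 14) is controlled by the neighbouring C5 methyl, which should sit pseudoaxial in 11 to avoid A(1,2) strain with the enolate methyl, so that the acceptor enters from the opposite face and the two methyl groups end cis. The step needs a single conjugate addition instead of a Michael–Michael sequence to a bicyclo[2.2.2]octanone, and aldol attack on a conjugated carbonyl: the silyl group on the intermediate enolate carbon and the quaternary ketal carbon next to the enone β-carbon should hold back the second conjugate addition, and the irreversible dehydration to the cross-ring dienone pulls the aldol equilibrium forward.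

Step 6
Reactants: 14 (4aR,5R)-4a,5-dimethyl-4,4a-dihydronaphthalene-2,6(3H,5H)-dione
Product: 16 (1R,8aR)-6-[(tert-butyldimethylsilyl)oxy]-1,8a-dimethyl-8,8a-dihydronaphthalen-2(1H)-one, via lithium enolate 15 (not isolated)
Conditions: LiN(SiMe3)2 (1.05 equiv), THF, −78 °C; then TBSCl, HMPA, −78 → 0 °C
Reagents that add atoms: tert-butyldimethylsilyl chloride, CC(C)(C)[Si](C)(C)Cl
Why: Kinetic deprotonation should take the unhindered C3 methylene of the ring A ketone in preference to the tertiary C5–H next to the quaternary carbon, and O-silylation of the enolate (silyl enol ether formation) masks that ketone as a cross-conjugated silyl dienol ether without touching the C5 stereocentre.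

Step 7
Reactants: 16 (1R,8aR)-6-[(tert-butyldimethylsilyl)oxy]-1,8a-dimethyl-8,8a-dihydronaphthalen-2(1H)-one
Product: 17 (1R,2S,8aR)-6-[(tert-butyldimethylsilyl)oxy]-1,8a-dimethyl-1,2,8,8a-tetrahydronaphthalen-2-ol
Conditions: iBu2AlH, CH2Cl2, −78 °C; aq. potassium sodium tartrate
Reagents that add atoms: none
Why: 1,2-Reduction of the remaining dienone carbonyl by the aluminium hydride should occur from the face opposite the axial angular methyl, which stands 1,3 to the carbonyl carbon (the bias known from 2-oxo steroids), so that the new C2 hydroxyl is cis to both methyl groups (2S).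

Step 8
Reactants: 6 (2E,4E,6R)-6-hydroxy-6-methylocta-2,4-dienoic acid; 17 (1R,2S,8aR)-6-[(tert-butyldimethylsilyl)oxy]-1,8a-dimethyl-1,2,8,8a-tetrahydronaphthalen-2-ol
Product: 19 (1R,2S,8aR)-6-[(tert-butyldimethylsilyl)oxy]-1,8a-dimethyl-1,2,8,8a-tetrahydronaphthalen-2-yl (2E,4E,6R)-6-hydroxy-6-methylocta-2,4-dienoate, via mixed anhydride 18 (not isolated)
Conditions: 6, 2,4,6-trichlorobenzoyl chloride, Et3N, THF, rt; then 17, DMAP, toluene, rt
Reagents that add atoms: none
Why: Yamaguchi esterification through the mixed anhydride acylates the secondary allylic hydroxyl with retention at C2, while the tertiary hydroxyl of the acid is too hindered to compete and the dienoyl unit has no γ-hydrogen on an sp3 carbon through which it could deconjugate.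

Step 9
Reactants: 19 (1R,2S,8aR)-6-[(tert-butyldimethylsilyl)oxy]-1,8a-dimethyl-1,2,8,8a-tetrahydronaphthalen-2-yl (2E,4E,6R)-6-hydroxy-6-methylocta-2,4-dienoate
Product: 21 (1R,2S,7R,8aR)-7-hydroxy-1,8a-dimethyl-6-oxo-1,2,6,7,8,8a-hexahydronaphthalen-2-yl (2E,4E,6R)-6-hydroxy-6-methylocta-2,4-dienoate (CNP0260852.1), via silyloxy epoxide 20 (not isolated)
Conditions: dimethyldioxirane (1.0 equiv), acetone/CH2Cl2, −78 °C; then Et3N·3HF, THF, 0 °C → rt
Reagents that add atoms: dimethyldioxirane, CC1(C)OO1
Why: Rubottom oxidation: dimethyldioxirane should epoxidise the silyl enol ether double bond, the most nucleophilic alkene present, from the face opposite the angular methyl, and fluoride opens the silyloxy epoxide to the α-hydroxy ketone, so that the C7 hydroxyl ends equatorial and trans to the C8a methyl (7R), which is also the thermodynamically preferred epimer.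

Compound list
1 | (S)-2-methylglycidol, [(2S)-2-methyloxiran-2-yl]methanol | C[C@]1(CO)CO1 | starting material
2 | (R)-2-methylbutane-1,2-diol | CC[C@@](C)(O)CO | intermediate
3 | triethyl 4-phosphonocrotonate, ethyl (E)-4-(diethoxyphosphoryl)but-2-enoate | CCOC(=O)/C=C/CP(=O)(OCC)OCC | starting material
4 | (R)-2-hydroxy-2-methylbutanal (not isolated) | CC[C@@](C)(O)C=O | intermediate
5 | ethyl (2E,4E,6R)-6-hydroxy-6-methylocta-2,4-dienoate | CC[C@@](C)(O)/C=C/C=C/C(=O)OCC | intermediate
6 | (2E,4E,6R)-6-hydroxy-6-methylocta-2,4-dienoic acid | CC[C@@](C)(O)/C=C/C=C/C(=O)O | intermediate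
7 | 4,4-dimethoxycyclohexa-2,5-dien-1-one | COC1(OC)C=CC(=O)C=C1 | starting material
8 | methylzinc dienolate of (R)-4,4-dimethoxy-5-methylcyclohex-2-en-1-one (not isolated) | C[Zn]OC1=C[C@@H](C)C(OC)(OC)C=C1 | intermediate
9 | (5R,6R)-4,4-dimethoxy-5,6-dimethylcyclohex-2-en-1-one (trans isomer, expected major; C6 is erased in step 5) | O=C1C=CC(OC)(OC)[C@H](C)[C@H]1C | intermediate
10 | 3-(trimethylsilyl)but-3-en-2-one | CC(=O)C(=C)[Si](C)(C)C | starting material
11 | lithium dienolate of 9 (not isolated) | [Li]OC1=C(C)[C@@H](C)C(OC)(OC)C=C1 | intermediate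
12 | (5R,6R)-4,4-dimethoxy-5,6-dimethyl-6-[3-oxo-2-(trimethylsilyl)butyl]cyclohex-2-en-1-one, mixture at the silyl-bearing carbon (not isolated) | CC(=O)C([Si](C)(C)C)C[C@@]1(C)C(=O)C=CC(OC)(OC)[C@@H]1C | intermediate
13 | (4aR,5R)-6,6-dimethoxy-4a,5-dimethyl-4,4a,5,6-tetrahydronaphthalen-2(3H)-one (not isolated) | COC1(OC)C=CC2=CC(=O)CC[C@]2(C)[C@H]1C | intermediate
14 | (4aR,5R)-4a,5-dimethyl-4,4a-dihydronaphthalene-2,6(3H,5H)-dione | O=C1C=CC2=CC(=O)CC[C@]2(C)[C@H]1C | intermediate
15 | lithium enolate of 14 at the ring A ketone (not isolated) | O=C1C=CC2=CC(O[Li])=CC[C@]2(C)[C@H]1C | intermediate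
16 | (1R,8aR)-6-[(tert-butyldimethylsilyl)oxy]-1,8a-dimethyl-8,8a-dihydronaphthalen-2(1H)-one | O=C1C=CC2=CC(O[Si](C)(C)C(C)(C)C)=CC[C@]2(C)[C@H]1C | intermediate
17 | (1R,2S,8aR)-6-[(tert-butyldimethylsilyl)oxy]-1,8a-dimethyl-1,2,8,8a-tetrahydronaphthalen-2-ol | O[C@H]1C=CC2=CC(O[Si](C)(C)C(C)(C)C)=CC[C@]2(C)[C@H]1C | intermediate
18 | (2E,4E,6R)-6-hydroxy-6-methylocta-2,4-dienoic 2,4,6-trichlorobenzoic anhydride (not isolated) | CC[C@@](C)(O)/C=C/C=C/C(=O)OC(=O)c1c(Cl)cc(Cl)cc1Cl | intermediate
19 | (1R,2S,8aR)-6-[(tert-butyldimethylsilyl)oxy]-1,8a-dimethyl-1,2,8,8a-tetrahydronaphthalen-2-yl (2E,4E,6R)-6-hydroxy-6-methylocta-2,4-dienoate | CC[C@@](C)(O)/C=C/C=C/C(=O)O[C@H]1C=CC2=CC(O[Si](C)(C)C(C)(C)C)=CC[C@]2(C)[C@H]1C | intermediate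
20 | 6,7-epoxide of 19 on the face opposite the C8a methyl, silyloxy group retained at C6 (not isolated) | CC[C@@](C)(O)/C=C/C=C/C(=O)O[C@H]1C=CC2=C[C@]3(O[Si](C)(C)C(C)(C)C)O[C@@H]3C[C@]2(C)[C@H]1C | intermediate
21 | CNP0260852.1, (1R,2S,7R,8aR)-7-hydroxy-1,8a-dimethyl-6-oxo-1,2,6,7,8,8a-hexahydronaphthalen-2-yl (2E,4E,6R)-6-hydroxy-6-methylocta-2,4-dienoate | CC[C@@](C)(O)/C=C/C=C/C(=O)O[C@H]1C=CC2=CC(=O)[C@H](O)C[C@]2(C)[C@H]1C | target

Total step count: 9. Longest linear sequence: 6 steps (steps 4 to 9, from 7); the acid 6 is made in 3 steps and joined in step 8.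

Steps most likely to fail

Step 5. The silyl-bearing enolate formed in the first conjugate addition may add a second time to the ring B enone (Michael–Michael closure to a bicyclo[2.2.2]octanone), or the acceptor may enter syn to the C5 methyl because the pseudoaxial methoxy group screens the other face. The fallback sets out from 9 and comes back at 13. Hydrogenation of 9 (H2, Pd/C, EtOAc) would give (2R,3R)-4,4-dimethoxy-2,3-dimethylcyclohexan-1-one F1, which has no enone for a second conjugate addition. Classical Robinson annulation of F1 with methyl vinyl ketone (KOH, MeOH, 0 °C; then NaOMe, MeOH, reflux) at the more substituted α-carbon, anti to the C3 methyl, would give (4aR,5R)-6,6-dimethoxy-4a,5-dimethyl-4,4a,5,6,7,8-hexahydronaphthalen-2(3H)-one F2. Dehydrogenation with chloranil (t-BuOH, reflux) would introduce the C7=C8 double bond and give 13, which is hydrolysed to 14 with 1 M HCl as in step 5.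

Step 7. Hydride delivery may show poor facial selectivity, and the dienylic alcohol may ionise on work-up. The fallback sets out from 16 and comes back at 19. The 2R epimer, (1R,2R,8aR)-6-[(tert-butyldimethylsilyl)oxy]-1,8a-dimethyl-1,2,8,8a-tetrahydronaphthalen-2-ol F3, whether it is the main product or is separated from a mixture, would not be discarded. It would be coupled with 6 in a Mitsunobu esterification (PPh3, diisopropyl azodicarboxylate, toluene, 0 °C), which inverts C2 and gives 19 directly, so that the inversion replaces step 8 for this material.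

Step 8. Acylation of the hindered axial allylic hydroxyl may be slow, the hydroxy acid may acylate itself, or the dienylic alcohol may ionise. The fallback sets out from 17 and comes back at 19. 17 would be acylated with the small diethylphosphonoacetic acid (N,N'-dicyclohexylcarbodiimide, DMAP, CH2Cl2) to give (1R,2S,8aR)-6-[(tert-butyldimethylsilyl)oxy]-1,8a-dimethyl-1,2,8,8a-tetrahydronaphthalen-2-yl 2-(diethoxyphosphoryl)acetate F4. Aldehyde 4 would be homologated with (triphenylphosphoranylidene)acetaldehyde (toluene, 60 °C) to (R,E)-4-hydroxy-4-methylhex-2-enal F5. Horner–Wadsworth–Emmons olefination of F4 with F5 (LiCl, iPr2NEt, MeCN) would then build the dienoate on the core and give 19.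

Further compounds
F1 | step 5 | (2R,3R)-4,4-dimethoxy-2,3-dimethylcyclohexan-1-one | O=C1CCC(OC)(OC)[C@H](C)[C@H]1C
F2 | step 5 | (4aR,5R)-6,6-dimethoxy-4a,5-dimethyl-4,4a,5,6,7,8-hexahydronaphthalen-2(3H)-one | COC1(OC)CCC2=CC(=O)CC[C@]2(C)[C@H]1C
F3 | step 7 | (1R,2R,8aR)-6-[(tert-butyldimethylsilyl)oxy]-1,8a-dimethyl-1,2,8,8a-tetrahydronaphthalen-2-ol | O[C@@H]1C=CC2=CC(O[Si](C)(C)C(C)(C)C)=CC[C@]2(C)[C@H]1C
F4 | step 8 | (1R,2S,8aR)-6-[(tert-butyldimethylsilyl)oxy]-1,8a-dimethyl-1,2,8,8a-tetrahydronaphthalen-2-yl 2-(diethoxyphosphoryl)acetate | CCOP(=O)(OCC)CC(=O)O[C@H]1C=CC2=CC(O[Si](C)(C)C(C)(C)C)=CC[C@]2(C)[C@H]1C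
F5 | step 8 | (R,E)-4-hydroxy-4-methylhex-2-enal | CC[C@@](C)(O)/C=C/C=O
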